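**Retrosynthetic overview**
1. Spiculoic acid B ⇐ intramolecular Diels–Alder reaction of the open-chain (2E,4Z,6S,7E,9E,11E)-pentaenoic acid. Both rings close together in this last step: the cyclohexene by the [4+2], the cyclopentene because the Z-C4=C5 olefin sits in the three-atom tether.
2. Pentaenoic acid ⇐ C8–C9 Suzuki–Miyaura coupling of a dienyl iodide with the alkenylborane from syn-hydroboration of a C7≡C8 alkyne.
3. Dienynoic acid ⇐ Heck reaction (C3–C4) of a (Z)-enol triflate with methacrylic acid.
4. (Z)-Enol triflate ⇐ enantioselective conjugate alkynylation of (E)-hex-4-en-3-one with a but-1-ynylboronate and O-triflation of the resulting (Z)-boron enolate. This sets the only pre-formed stereocentre (C6) and the Z-olefin in one operation.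
5. Dienyl iodide ⇐ cinnamaldehyde by one-carbon homologation to the enyne and syn-ethylcupration/iodination.

Assumption: (S)-3,3'-diiodo-1,1'-bi-2-naphthol is taken to deliver the alkynyl group to the Re face of the β-carbon of the enone (giving the 5R triflate); if the sense of induction is the opposite, the (R)-catalyst is used and nothing else changes.

Step 1
Reactants: 1 but-1-yne
Product: 4 bis(propan-2-yl) (but-1-yn-1-yl)boronate, via lithium but-1-yn-1-ide 2 (not isolated), via lithium alkynyltriisopropoxyborate 3 (not isolated)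
Conditions: n-BuLi, THF, −78 °C; B(Oi-Pr)3, −78 °C; HCl·Et2O, −78 °C → rt; distillation
Reagents that add atoms: triisopropyl borate, CC(C)OB(OC(C)C)OC(C)C
Why: Deprotonation of the terminal alkyne, borylation of the acetylide to the borate and removal of one isopropoxide with anhydrous HCl is the standard preparation of distillable dialkyl 1-alkynylboronates; no stereocentre is involved.

Step 2
Reactants: 4 bis(propan-2-yl) (but-1-yn-1-yl)boronate; 5 (4E)-hex-4-en-3-one
Product: 7 (3Z,5R)-5-methylnon-3-en-6-yn-3-yl trifluoromethanesulfonate, via (Z)-boron enolate 6 (not isolated)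
Conditions: (S)-3,3'-diiodo-1,1'-bi-2-naphthol (20 mol %), 4 Å MS, CH2Cl2, rt → 40 °C; then KOt-Bu, PhNTf2, THF, −78 → 0 °C; cold dilute aq HCl work-up
Reagents that add atoms: N-phenylbis(trifluoromethanesulfonimide), O=S(=O)(N(c1ccccc1)S(=O)(=O)C(F)(F)F)C(F)(F)F
Why: Proposed new method: the closest known reaction type is the binaphthol-catalysed conjugate alkynylboration of s-cis enones, in which the six-membered chair transition state fixes the Z geometry of the dialkoxyboron enolate and the 3,3'-diiodobinaphthol ligand directs the alkynyl group to one face of the β-carbon (here the Re face, giving the R methyl stereocentre); the new element is to convert that boron enolate in the same flask into its alkoxide "ate" complex (as is done for alkylation of catalytically generated boron enolates) and O-sulfonylate it with PhNTf2, which traps the enolate regiospecifically toward C4=C5 before any proton transfer can equilibrate it.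

Step 3
Reactants: 7 (3Z,5R)-5-methylnon-3-en-6-yn-3-yl trifluoromethanesulfonate; 8 methacrylic acid
Product: 9 (2E,4Z,6R)-4-ethyl-2,6-dimethyldeca-2,4-dien-7-ynoic acid
Conditions: Pd(OAc)2 (5 mol %), PPh3 (10 mol %), n-Bu4NCl, K2CO3, DMF, 60 °C; then aq HCl
Reagents that add atoms: none
Why: Heck reaction: zerovalent palladium inserts into the enol triflate with retention of the Z geometry, the alkenylpalladium adds to the CH2 terminus of methacrylate, and syn β-hydride elimination toward the new allylic CH2 gives the conjugated (2E,4Z)-dienoic acid, while the carboxylate form keeps the C6–H non-acidic so the stereocentre is untouched.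

Step 4
Reactants: 10 (E)-cinnamaldehyde
Product: 11 [(1E)-but-1-en-3-yn-1-yl]benzene
Conditions: TMSCHN2, LiN(i-Pr)2, THF, −78 °C → rt
Reagents that add atoms: trimethylsilyldiazomethane, C[Si](C)(C)C=[N+]=[N-]
Why: Colvin rearrangement: lithiated trimethylsilyldiazomethane adds to the aldehyde, Peterson-type loss of silanolate gives a diazoalkene, and loss of N2 with a 1,2-hydrogen shift of the alkylidene carbene gives the terminal alkyne without touching the E-styryl olefin.

Step 5
Reactants: 11 [(1E)-but-1-en-3-yn-1-yl]benzene
Product: 13 [(1E,3E)-3-ethyl-4-iodobuta-1,3-dien-1-yl]benzene, via dienylcopper 12 (not isolated)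
Conditions: EtMgBr, CuBr·SMe2, Et2O/Me2S, −45 °C; 11, −25 °C; then I2, THF, −50 → 0 °C
Reagents that add atoms: ethylmagnesium bromide, CC[Mg]Br; iodine, II
Why: Normant carbocupration: ethylcopper adds syn across the terminal alkyne with ethyl at the internal carbon, and iodinolysis of the dienylcopper with retention gives the iodide with iodine cis to ethyl and trans to the styryl group (3E).

Step 6
Reactants: 9 (2E,4Z,6R)-4-ethyl-2,6-dimethyldeca-2,4-dien-7-ynoic acid; 13 [(1E,3E)-3-ethyl-4-iodobuta-1,3-dien-1-yl]benzene
Product: 16 spiculoic acid B, via bis(boryl) intermediate 14 (not isolated), via pentaenoic acid 15 (not isolated)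
Conditions: 9-BBN-H (2.2 equiv), THF, 0 °C → rt; then 13, PdCl2(dppf) (5 mol %), aq NaOH, degassed THF, rt → 40 °C; then aq HCl to pH 3, 45 °C
Reagents that add atoms: none
Why: The acid is masked in situ as its acyloxyborane, syn-hydroboration of the internal alkyne puts boron on the less hindered ethyl-bearing carbon, and Suzuki–Miyaura coupling with retention at both partners gives the all-E triene; after protonation the pentaenoic acid undergoes the biomimetic intramolecular Diels–Alder reaction, in which the dienophile adds to the diene face anti to the C6 methyl group (C6–H eclipses the C8 ethyl group to avoid allylic 1,3-strain) through the CO2H-endo, tether-anti transition state, so the E olefin geometries fix C2 and C10 and the single methyl stereocentre fixes C7 and C3 with a trans ring fusion (chain numbering of 15).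

**Compound list**
1 | but-1-yne | CCC#C | starting material
2 | lithium but-1-yn-1-ide | [Li]C#CCC | intermediate
3 | lithium (but-1-yn-1-yl)tris(propan-2-yloxy)borate | [Li+].CCC#C[B-](OC(C)C)(OC(C)C)OC(C)C | intermediate
4 | bis(propan-2-yl) (but-1-yn-1-yl)boronate | CCC#CB(OC(C)C)OC(C)C | intermediate
5 | (4E)-hex-4-en-3-one | CCC(=O)/C=C/C | starting material
6 | bis(propan-2-yl) (3Z,5R)-5-methylnon-3-en-6-yn-3-yl borate (Z-boron enolate) | CC/C(OB(OC(C)C)OC(C)C)=C/[C@@H](C)C#CCC | intermediate
7 | (3Z,5R)-5-methylnon-3-en-6-yn-3-yl trifluoromethanesulfonate | CC/C(OS(=O)(=O)C(F)(F)F)=C/[C@@H](C)C#CCC | intermediate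
8 | 2-methylprop-2-enoic acid (methacrylic acid) | CC(=C)C(=O)O | starting material
9 | (2E,4Z,6R)-4-ethyl-2,6-dimethyldeca-2,4-dien-7-ynoic acid | OC(=O)/C(C)=C/C(CC)=C\[C@@H](C)C#CCC | intermediate
10 | (2E)-3-phenylprop-2-enal (cinnamaldehyde) | O=C/C=C/c1ccccc1 | starting material
11 | [(1E)-but-1-en-3-yn-1-yl]benzene | C#C/C=C/c1ccccc1 | intermediate
12 | [(1E,3E)-2-ethyl-4-phenylbuta-1,3-dien-1-yl]copper (as its MgBr2 complex) | [Cu]/C=C(CC)/C=C/c1ccccc1 | intermediate
13 | [(1E,3E)-3-ethyl-4-iodobuta-1,3-dien-1-yl]benzene | I/C=C(CC)/C=C/c1ccccc1 | intermediate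
14 | 9-borabicyclo[3.3.1]nonan-9-yl (2E,4Z,6S,7Z)-8-(9-borabicyclo[3.3.1]nonan-9-yl)-4-ethyl-2,6-dimethyldeca-2,4,7-trienoate | O=C(OB1C2CCCC1CCC2)/C(C)=C/C(CC)=C\[C@@H](C)/C=C(CC)/B1C2CCCC1CCC2 | intermediate
15 | (2E,4Z,6S,7E,9E,11E)-4,8,10-triethyl-2,6-dimethyl-12-phenyldodeca-2,4,7,9,11-pentaenoic acid (formed as its sodium salt and freed with HCl) | OC(=O)/C(C)=C/C(CC)=C\[C@@H](C)/C=C(CC)/C=C(CC)/C=C/c1ccccc1 | intermediate
16 | spiculoic acid B: (1R,3aR,4R,5S,7aS)-3,5,7-triethyl-1,4-dimethyl-5-[(E)-2-phenylethenyl]-3a,4,5,7a-tetrahydro-1H-indene-4-carboxylic acid | CCC1=C[C@@](/C=C/c2ccccc2)(CC)[C@](C)(C(=O)O)[C@H]2C(CC)=C[C@@H](C)[C@H]12 | target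

The descriptor at the methyl-bearing carbon changes R (7, 9) → S (14, 15) → R (16) only because the CIP priorities of its neighbours change; the centre itself is never touched after step 2.

**Step count**
Total: 6 steps. Longest linear sequence: 4 steps (steps 1, 2, 3, 6); iodide 13 is made in parallel in 2 steps (steps 4, 5).

**Steps most likely to fail**

Step 2. The aliphatic β-methyl enone may react slowly or with modest enantioselectivity under binaphthol catalysis, and the triflation of a dialkoxyboron enolate is untested. The fallback sets out from 1 and 5 and comes back at 9. Compound 1 is deprotonated (n-BuLi) and transmetalated with Et2AlCl to diethyl(but-1-yn-1-yl)aluminium F1. Its uncatalysed conjugate addition to 5 through the s-cis enone (six-membered transition state, Et2O/hexane, rt) gives the racemic diethylaluminium (Z)-enolate F2, a far more nucleophilic enolate, which is O-triflated with Tf2O at −78 °C to the racemic (Z)-enol triflate F3. Heck coupling with 8 under the step 3 conditions gives the racemic dienynoic acid F4. This is resolved by crystallisation of its salt with one enantiomer of 1-phenylethan-1-amine, the 1-phenylethan-1-aminium (6R)-carboxylate F5, and acidification returns 9. Which enantiomer of the amine gives the less soluble salt of the (6R)-acid has to be found by trial.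

Step 3. With a 1,1-disubstituted acrylate, β-hydride elimination can also go toward the methyl group (giving the 2-methylene isomer) or give some 2Z product, and the alkyne could intercept the alkenylpalladium. The fallback sets out from 7 and comes back at 9. Reductive carbonylation of 7 (Pd(OAc)2, dppp, CO 1 atm, Et3SiH, DMF, 60 °C) gives, with retention of the Z geometry, (2Z,4R)-2-ethyl-4-methyloct-2-en-5-ynal F6. A Horner–Wadsworth–Emmons reaction of F6 with the dianion of 2-(diethoxyphosphoryl)propanoic acid (NaH, THF, 0 °C) then builds the E-configured C2=C3 bond and gives 9 directly.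

Step 6. This step carries the most risk: the Z-olefin in the tether makes the cyclopentene-forming transition state strained, so a thermal 1,5-hydrogen shift of the doubly allylic C6–H into the (4Z)-dienoic acid, or the cis-fused (CO2H-exo) adduct, could compete. The hydroboration may also give some of the C7-boryl regioisomer. The fallback sets out from 9 and 13 and comes back at 16. Compound 9 is esterified (TMSCHN2, MeOH/toluene) to the methyl ester F7, hydroborated (9-BBN-H, 1.1 equiv) to the alkenylborane F8 and coupled with 13 (PdCl2(dppf), aq K3PO4, rt) to the pentaene methyl ester F9, which is isolated cold. The Diels–Alder step is then run on its own under Lewis acid activation of the ester (MeAlCl2, CH2Cl2, −78 → −20 °C), which lowers the cycloaddition barrier below that of the hydrogen shift and strengthens the ester-endo (trans-fusion) preference, giving spiculoic acid B methyl ester F10. SN2 demethylation of this hindered ester (LiSPr, HMPA, rt) gives 16.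

**Further compounds**
F1 | step 2 | diethyl(but-1-yn-1-yl)aluminium | CCC#C[Al](CC)CC
F2 | step 2 | racemic diethyl{[(3Z)-5-methylnon-3-en-6-yn-3-yl]oxy}aluminium | CC/C(O[Al](CC)CC)=C/C(C)C#CCC
F3 | step 2 | racemic (3Z)-5-methylnon-3-en-6-yn-3-yl trifluoromethanesulfonate | CC/C(OS(=O)(=O)C(F)(F)F)=C/C(C)C#CCC
F4 | step 2 | racemic (2E,4Z)-4-ethyl-2,6-dimethyldeca-2,4-dien-7-ynoic acid | OC(=O)/C(C)=C/C(CC)=C\C(C)C#CCC
F5 | step 2 | 1-phenylethan-1-aminium (2E,4Z,6R)-4-ethyl-2,6-dimethyldeca-2,4-dien-7-ynoate (the SMILES omits the configuration of the amine) | [O-]C(=O)/C(C)=C/C(CC)=C\[C@@H](C)C#CCC.CC([NH3+])c1ccccc1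
F6 | step 3 | (2Z,4R)-2-ethyl-4-methyloct-2-en-5-ynal | O=C/C(CC)=C\[C@@H](C)C#CCC
F7 | step 6 | methyl (2E,4Z,6R)-4-ethyl-2,6-dimethyldeca-2,4-dien-7-ynoate | COC(=O)/C(C)=C/C(CC)=C\[C@@H](C)C#CCC
F8 | step 6 | methyl (2E,4Z,6S,7Z)-8-(9-borabicyclo[3.3.1]nonan-9-yl)-4-ethyl-2,6-dimethyldeca-2,4,7-trienoate | COC(=O)/C(C)=C/C(CC)=C\[C@@H](C)/C=C(CC)/B1C2CCCC1CCC2
F9 | step 6 | methyl (2E,4Z,6S,7E,9E,11E)-4,8,10-triethyl-2,6-dimethyl-12-phenyldodeca-2,4,7,9,11-pentaenoate | COC(=O)/C(C)=C/C(CC)=C\[C@@H](C)/C=C(CC)/C=C(CC)/C=C/c1ccccc1
F10 | step 6 | methyl (1R,3aR,4R,5S,7aS)-3,5,7-triethyl-1,4-dimethyl-5-[(E)-2-phenylethenyl]-3a,4,5,7a-tetrahydro-1H-indene-4-carboxylate | CCC1=C[C@@](/C=C/c2ccccc2)(CC)[C@](C)(C(=O)OC)[C@H]2C(CC)=C[C@@H](C)[C@H]12
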